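Late in Monday's run Q stops rising, at 34.8% after 1.33 min and 34.8% after 2.50 min, and that share of 0.60 M of E is 0.209 M, the G charged. So E and G go one to one and G is the limiting reagent. The charge of G over the charge of E, here 70.0%, is the ceiling on Q, in percent of the E charged.

| flask | E | G | remark | time |
|---|---|---|---|---|
| Friday's | 0.15 M | 0.21 M | run made earlier |  |
| Monday's | 0.60 M | 0.21 M | run made earlier |  |
| Sunday's | 0.30 M | 0.42 M | run made earlier |  |
| flask | 0.30 M | 0.210 M |  | 4.0 min |

| run | time / min | E / % | Q / % |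
|---|---|---|---|
| Friday's | 0.167 | 89.4 | 10.3 |
| Friday's | 0.500 | 71.9 | 27.8 |
| Friday's | 0.833 | 58.8 | 40.7 |
| Friday's | 1.33 | 44.8 | 55.4 |
| Friday's | 2.00 | 32.1 | 68.2 |
| Friday's | 2.50 | 24.9 | 75.0 |
| Monday's | 0.200 | 88.1 | 11.8 |
| Monday's | 0.333 | 82.7 | 17.4 |
| Monday's | 0.500 | 77.1 | 23.2 |
| Monday's | 0.833 | 68.9 | 31.0 |
| Monday's | 1.33 | 65.1 | 34.8 |
| Monday's | 2.50 | 64.6 | 34.8 |
| Sunday's | 0.200 | 83.1 | 17.1 |
| Sunday's | 0.333 | 73.3 | 26.0 |
| Sunday's | 0.667 | 55.7 | 44.5 |
| Sunday's | 1.33 | 33.7 | 66.1 |
| Sunday's | 2.50 | 15.9 | 84.3 |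

(standard deviation of a reading: 0.3 percentage points)

- amount of E in the flask at 4.0 min, in percent of the E charged
- amount of Q in the flask at 4.0 min, in percent of the E charged



Which numbers must we know well? The charges come first: 10 percent off in G moves the ceiling by 7 percentage points. The rate constant k counts for less, but we need it to see whether G is used up in time.

First readings give a fractional loss of E of 0.671 /min on Friday and 0.633 /min on Monday, so the rate is first order in E. Sunday, with 0.42 M of G, gives 0.926 /min, a ratio to Friday of 1.38, near 1.41, so we take order 0.5 in G. Sunday's reading, brought to the flask's charge c = 0.210 M of G, then gives k = 0.675 /min, the fractional loss of E at [G] = c. The balance of G in the flask is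

d√([G]/c)/dt = −(k/2)[E]/c, with [E] = [G] + 0.0900 M.

Taking [E] where [G] is a quarter of its charge, our estimate has [G] reach zero near 4.37 min. Our reckoning leaves Q 0.2 points under the ceiling at 4.0 min, so Q 69.8% and E 30.2%. With k 10 percent lower, the shortfall is 0.86 points.

The forecast, “meaning half order in G”, gives E 30.3% (29.9% to 30.9%) and Q 69.7% (69.1% to 70.1%). The flask gives E 30.3% and Q 69.7%.

    E + G → Q, rate k1*[E]*[G]^0.5 (k = 0.0250 /M^0.5/s)

In the flask the half-life of E on this path at 0.740 min is 1.4 min, shorter than the 4.0 min allowed. At 4.00 min the slowest mode has a half-life of 0.275 min, far shorter again, and 0.36% of the G remains, with Q at 69.7%, just under its ceiling of 70.0%. In the neighbour flask with 0.084 M of G the ceiling is 28.0%; computed, it holds Q 28.0% and E 72.0% at 4.00 min, with 0% of its G left.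

The data come from a simulation with made-up constants, noise included.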